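The constants of the proposed steps were unknown to me, so I looked in the earlier runs for something nearly constant and froze it. I kept a ledger of the substrate.

| flask | substrate | coupling partner | free catalyst | impurity | remark | time |
|---|---|---|---|---|---|---|
| Sunday's | 0.87 M | 1.5 M | 9.3 mM | 0.97 mM | run made earlier |  |
| Tuesday's | 1.7 M | 1.5 M | 9.3 mM | 0.97 mM | run made earlier |  |
| Monday's | 1 M | 1.5 M | 9.3 mM | 0.71 mM | run made earlier |  |
| eta | 1.0 M | 1.50 M | 9.3 mM | 0.97 mM |  | 10 h |
| delta | 2.0 M | 1.50 M | 9.3 mM | 0.50 mM |  | 10 h |

- Sunday's (time / h: target / %): 0.500: 4.7; 1.33: 9.7; 3.00: 18.6; 8.00: 44.7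
- Tuesday's (time / h: target / %): 2.00: 8.9; 4.00: 11.7; 5.00: 13.8; 8.00: 24.1
- Monday's (time / h: target / %): 2.00: 11.2; 4.00: 23.0; 5.00: 28.4; 8.00: 40.6

(each reading ± 1 percentage point)

- percentages count the substrate that a species holds: one self-condensation product counts as two
- target is meant together with its idle adduct
- what was read earlier has a scatter of 1 percentage point, one standard deviation
- steps that have been proposed: coupling partner + free catalyst <-> catalyst intermediate A; catalyst intermediate A -> catalyst intermediate B; substrate + catalyst intermediate B -> catalyst intermediate C; catalyst intermediate C -> free catalyst + target; free catalyst + impurity -> spent catalyst; coupling partner + target <-> idle adduct; 2 substrate -> self-condensation product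

* which one finishes higher in amount of target, in percent of the substrate charged ("neither" within 2 percentage points) (eta / delta / neither)
* amount of target at the end, in percent of the substrate charged, eta
* amount of target at the end, in percent of the substrate charged, delta

1. I booked the substrate charged as target (idle adduct counted in), as self-condensation product, or as unreacted, and left out of the ledger what catalyst intermediate C holds at a given moment.
2. I booked one catalyst lost per impurity, as the proposed step has it. That left 8.33 mM of working catalyst in eta and 8.80 mM in delta.
3. From each last reading, at 8.00 h, I reckoned target made per hour per working catalyst: 5.84 h⁻¹ on Sunday, 6.15 h⁻¹ on Tuesday and 5.91 h⁻¹ on Monday, although Tuesday's substrate was twice Sunday's.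
4. Their mean, 5.96 h⁻¹, is the working turnover rate, target made per hour per working catalyst, the usual turnover frequency.
5. Frozen for 10 h, it put 49.7% of eta's substrate and 26.2% of delta's into target.
6. The remainder, 50.3% in eta and 73.8% in delta, I booked as self-condensed or unreacted. The runs did not split it, and freezing the rate assumed that substrate lasted.

The forecast said eta, with 48% for eta and 27% for delta, on the ground that “the reaction is near zero order in substrate”. My entry for eta lay above its figure, my entry for delta below, in the same order.

Eta finished at 45.1% and delta at 25.1%, so eta finished higher, as forecast. Beside its target, eta held 50.6% as self-condensation product and 4.17% as substrate at 10.0 h. My frozen target entry for eta with those two comes to 104% of the charge, so in eta the frozen rate overdraws the ledger. Eta's working turnover rate averaged 5.41 h⁻¹ over its 10 h, lower than the 5.96 h⁻¹ read from the runs.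

    coupling partner + free catalyst ⇌ catalyst intermediate A (K = 0.640 M⁻¹, k = 12.0 M⁻¹ h⁻¹)
    catalyst intermediate A → catalyst intermediate B (k = 280 h⁻¹)
    substrate + catalyst intermediate B → catalyst intermediate C (k = 140 M⁻¹ h⁻¹)
    catalyst intermediate C → free catalyst + target (k = 15.0 h⁻¹)
    free catalyst + impurity → spent catalyst (k = 7200 M⁻¹ h⁻¹)
    coupling partner + target ⇌ idle adduct, settled at all times (K = 0.980 M⁻¹)
    2 substrate → self-condensation product (k = 0.150 M⁻¹ h⁻¹)

A second flask had eta's recipe with 0.0023 M of free catalyst, which leaves 1.33 mM working, so the frozen rate gives 7.93% of the substrate as target. The computed flask gave 8.85%.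

(The data stem from a simulated flask from invented constants, noise included.)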